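We decide to reckon this flask by following one catalyst round its cycle and adding up its waits.

    catalyst intermediate D ⇌ free catalyst + product (K1 = 0.016 M, k1 = 0.0014 s⁻¹)
    reagent + free catalyst ⇌ catalyst intermediate A (K2 = 4.1 M⁻¹, k2 = 0.013 M⁻¹ s⁻¹)
    reagent + by-product ⇌ idle adduct, settled at all times (K3 = 7.6 M⁻¹)
    catalyst intermediate A → catalyst intermediate B (k4 = 0.0011 s⁻¹)
    substrate + catalyst intermediate C → catalyst intermediate D (k5 = 0.0042 M⁻¹ s⁻¹)
    catalyst intermediate B ⇌ by-product + catalyst intermediate C (K6 = 0.10 M, k6 = 0.14 s⁻¹)

substrate 0.050 M; reagent 0.0900 M; free catalyst 1.2 mM; time 12 h

* part of the substrate that has reacted at 12 h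
* share of the unused reagent that is free and not bound as idle adduct, at 12 h

- what is said of by-product includes idle adduct
- run time (flask): 12 h

With the catalyst forms steady, each form holds a catalyst for a wait. Free catalyst waits 0.922 h at charged [reagent], the way back from catalyst intermediate A included; intermediate A waits 0.253 h, intermediate C 1.32 h at charged [substrate], and intermediate D 0.198 h. We pass over intermediate B, whose step runs far faster than the one feeding it. The sum of the waits is the cycle time, the time one catalyst needs for one turn: 2.70 h. Intermediate C has the longest wait, about half of the cycle, so we expect it to be the resting state.

The curve follows. The catalyst is charged free, so product starts with zero slope. Its first knee comes as intermediate C fills, which we take to cost about that form's wait. Then the slope is catalyst over cycle time, 0.445 mM h⁻¹, so at 12 h we commit to 4.75 mM of product, or 9.51% conversion. Reagent exceeds substrate, so substrate is the limiting reagent and the curve heads for full conversion. The straight line meets that level at 112 h, but the waits at free catalyst and intermediate C lengthen as [reagent] and [substrate] fall, and product can carry free catalyst back to intermediate D, so we expect the curve to bend before then.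

By-product leaves before intermediate C, so it escapes that lag: about 5.34 mM is made. Taking the adduct balance as settled, with 0.684 bound per free by-product, leaves 3.17 mM free, and the free share of reagent is 97.6%.

The forecast, from “catalyst total equals the flux times the sum of the residence times”, gives 9.2%, a little below our figure, and 97.7%.

The flask gives 9.27% and 97.6%, and 57.3% at 120 h. The neighbour flask has 0.022 M of reagent. Its free-catalyst wait grows to 3.77 h, so the cycle time of 2.70 h becomes 5.54 h, twice as long. With the same lag, we reckon 4.62%; that flask gives 4.34%, so the flask converts twice as much as its neighbour. Reckoned at charged [reagent], the free wait is 68.1% of the neighbour flask's cycle; the reading for free catalyst in that flask is 64.0% of the catalyst charged at 12.0 h.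

(The constants belong to no real substance; what happens was integrated by code.)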